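The route rests on cutting the aryl ether bond O1–C7a of ring C. In ring B, C7a is para to C5, and C5 carries the furofuran carbon C7'; held at the aldehyde level, that carbon activates a fluorine on C7a. The precursor is therefore an open-chain (1S,2S) fluoro aldehyde from an anti-aldol reaction, with a free benzylic hydroxyl on the future C2 and a triisopropylsilyl ether on the primary oxygen. Base-induced intramolecular nucleophilic aromatic substitution then closes ring C in one operation, breaking no bond at C2 or C3, so the anti pair is locked irreversibly as the cis-dihydrobenzofuran. The surviving formyl group seeds the furofuran.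

Key step: step 10

**Conventions and remarks**

- Locants: dihydrobenzofuran O1, C2, C3, C3a, C4 to C7, C7a. Ring A is the guaiacyl ring on C2, ring B the benzo ring, ring C the five-membered oxygen ring. Furofuran carbons are C7', C8', C9' on the ring B side and C7'', C8'', C9'' on the syringyl side.
- Abbreviations: TIPS = triisopropylsilyl; Men = (1R,2S,5R)-menthyl; Syr(Bn) = 4-benzyloxy-3,5-dimethoxyphenyl; DBF = (2S,3S)-2-(4-benzyloxy-3-methoxyphenyl)-7-methoxy-3-[(TIPS-oxy)methyl]-2,3-dihydro-1-benzofuran-5-yl.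
- Structure check: the target is (2S,3S), cis, in ring C and (7'S,8'R,7''S,8''R), both aryl groups exo, in the furofuran. The (1S,2S) open-chain precursor is anti in the aldol sense and maps onto the cis ring. The (5R)-menthyloxybutenolide leads to (8'R,8''R), as required.
- Design changes:
  - The primary oxygen carries TIPS, not a smaller silyl group. A smaller group could migrate to the neighbouring alkoxide, and the freed primary oxygen would then attack C7a in an equally favourable 5-exo closure.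
  - The ring B carbon substituent is installed by sterically controlled C–H borylation rather than lithiation, because the position between the methoxy and acetal groups would compete for a base.
  - The carbinol formed at C7' in the three-component step is not relied on. Zimmerman–Traxler addition of the lactone enolate should favour the threo epimer, which a retentive ring closure would turn into an endo aryl group. Acid equilibration is excluded because it would also ionise C2–O1 and erode the cis ring. Both benzylic carbinols are therefore set by reduction of a 1,4-diketone, and the furofuran is closed at the primary carbons only.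
- Assumption: in the MgCl2-catalysed aldol the aldehyde is taken to attack the chelated Z-enolate of the (S)-4-benzyl imide on the face opposite the benzyl group, the sense seen in alkylations of this auxiliary, which gives the (2R,3S) adduct.

**Route**

Step 1
Reactants: 1 4-fluoro-3-methoxybenzaldehyde
Product: 2 2-(4-fluoro-3-methoxyphenyl)-1,3-dioxolane
Conditions: ethylene glycol, p-TsOH·H2O (cat.), toluene, reflux, Dean–Stark trap
Reagents that add atoms: ethylene glycol, OCCO
Why: Acid-catalysed acetalisation with azeotropic removal of water masks the formyl group against the boron, enolate and hydride reagents of steps 2 to 8.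

Step 2
Reactants: 2 2-(4-fluoro-3-methoxyphenyl)-1,3-dioxolane
Product: 3 2-[5-(1,3-dioxolan-2-yl)-2-fluoro-3-methoxyphenyl]-4,4,5,5-tetramethyl-1,3,2-dioxaborolane
Conditions: B2pin2 (1.0 equiv), [Ir(OMe)(cod)]2 (1.5 mol%), 4,4'-di-tert-butyl-2,2'-bipyridine (3 mol%), THF, 70 °C
Reagents that add atoms: bis(pinacolato)diboron, CC1(C)OB(OC1(C)C)B1OC(C)(C)C(C)(C)O1
Why: Iridium-catalysed aromatic C–H borylation is sterically controlled, and of the three ring hydrogens one lies between the acetal and the methoxy group, one is ortho to the bulky acetal, and only the one ortho to the small fluorine is accessible.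

Step 3
Reactants: 3 2-[5-(1,3-dioxolan-2-yl)-2-fluoro-3-methoxyphenyl]-4,4,5,5-tetramethyl-1,3,2-dioxaborolane; 4 ethyl bromoacetate
Product: 5 ethyl [5-(1,3-dioxolan-2-yl)-2-fluoro-3-methoxyphenyl]acetate
Conditions: Pd(OAc)2 (3 mol%), P(o-tol)3 (9 mol%), K3PO4, THF/H2O, rt
Reagents that add atoms: none
Why: Suzuki–Miyaura coupling of the arylboronate with the α-bromo ester builds the arylacetate in one step under basic conditions that leave the acetal intact.

Step 4
Reactants: 5 ethyl [5-(1,3-dioxolan-2-yl)-2-fluoro-3-methoxyphenyl]acetate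
Product: 6 [5-(1,3-dioxolan-2-yl)-2-fluoro-3-methoxyphenyl]acetic acid
Conditions: LiOH·H2O, THF/H2O, rt; then 1 M HCl to pH 4, 0 °C
Reagents that add atoms: lithium hydroxide, [Li+].[OH-]
Why: Saponification of the ethyl ester gives the acid, and the base-stable dioxolane survives the brief, cold and only mildly acidic work-up.

Step 5
Reactants: 6 [5-(1,3-dioxolan-2-yl)-2-fluoro-3-methoxyphenyl]acetic acid; 7 (S)-4-benzyl-1,3-oxazolidin-2-one
Product: 9 (S)-4-benzyl-3-{[5-(1,3-dioxolan-2-yl)-2-fluoro-3-methoxyphenyl]acetyl}-1,3-oxazolidin-2-one, via mixed pivalic anhydride 8 (not isolated)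
Conditions: t-BuCOCl, Et3N, THF, −20 °C; then 7, LiCl, −20 °C → rt
Reagents that add atoms: none
Why: One-pot N-acylation of the auxiliary through the mixed anhydride, with LiCl and Et3N activating the oxazolidinone, is the standard way to make such imides from arylacetic acids.

Step 6
Reactants: 9 (S)-4-benzyl-3-{[5-(1,3-dioxolan-2-yl)-2-fluoro-3-methoxyphenyl]acetyl}-1,3-oxazolidin-2-one; 10 O-benzylvanillin (4-benzyloxy-3-methoxybenzaldehyde)
Product: 12 (4S)-4-benzyl-3-[(2R,3S)-3-(4-benzyloxy-3-methoxyphenyl)-2-[5-(1,3-dioxolan-2-yl)-2-fluoro-3-methoxyphenyl]-3-hydroxypropanoyl]-1,3-oxazolidin-2-one, via trimethylsilyl ether 11 (not isolated)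
Conditions: MgCl2 (20 mol%), Et3N, Me3SiCl, EtOAc, rt; then PPTS (cat.), MeOH, 0 °C
Reagents that add atoms: none
Why: Magnesium halide-catalysed anti-aldol reaction of an N-acyloxazolidinone (Evans anti-aldol), in which soft enolisation gives the chelated Z-enolate, the non-enolisable aldehyde adds on the face away from the auxiliary benzyl group so that the α-carbon (future C3) is set by the auxiliary and the carbinol carbon (future C2) by the anti preference of the magnesium enolate, and silylation of the aldolate blocks retro-aldol before mild desilylation.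

Step 7
Reactants: 12 (4S)-4-benzyl-3-[(2R,3S)-3-(4-benzyloxy-3-methoxyphenyl)-2-[5-(1,3-dioxolan-2-yl)-2-fluoro-3-methoxyphenyl]-3-hydroxypropanoyl]-1,3-oxazolidin-2-one
Product: 13 (1S,2S)-1-(4-benzyloxy-3-methoxyphenyl)-2-[5-(1,3-dioxolan-2-yl)-2-fluoro-3-methoxyphenyl]propane-1,3-diol
Conditions: LiBH4, MeOH (1 equiv), THF, 0 °C
Reagents that add atoms: none
Why: Reductive cleavage of the imide by LiBH4 gives the primary alcohol and returns the auxiliary without a base strong enough to epimerise the α-aryl centre.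

Step 8
Reactants: 13 (1S,2S)-1-(4-benzyloxy-3-methoxyphenyl)-2-[5-(1,3-dioxolan-2-yl)-2-fluoro-3-methoxyphenyl]propane-1,3-diol
Product: 14 (1S,2S)-1-(4-benzyloxy-3-methoxyphenyl)-2-[5-(1,3-dioxolan-2-yl)-2-fluoro-3-methoxyphenyl]-3-(TIPS-oxy)propan-1-ol
Conditions: i-Pr3SiCl, imidazole, DMF, 0 °C → rt
Reagents that add atoms: chlorotriisopropylsilane, CC(C)[Si](Cl)(C(C)C)C(C)C
Why: The bulky silyl chloride silylates the primary hydroxyl far faster than the hindered secondary benzylic one (selective silyl ether formation).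

Step 9
Reactants: 14 (1S,2S)-1-(4-benzyloxy-3-methoxyphenyl)-2-[5-(1,3-dioxolan-2-yl)-2-fluoro-3-methoxyphenyl]-3-(TIPS-oxy)propan-1-ol
Product: 15 3-[(1S,2S)-1-(4-benzyloxy-3-methoxyphenyl)-1-hydroxy-3-(TIPS-oxy)propan-2-yl]-4-fluoro-5-methoxybenzaldehyde
Conditions: PPTS (0.2 equiv), acetone/H2O (9:1), 50 °C
Reagents that add atoms: water, O
Why: Mild acid-catalysed acetal hydrolysis frees the formyl group with an acid too weak to ionise the benzylic alcohol or cleave the TIPS ether.

Step 10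
Reactants: 15 3-[(1S,2S)-1-(4-benzyloxy-3-methoxyphenyl)-1-hydroxy-3-(TIPS-oxy)propan-2-yl]-4-fluoro-5-methoxybenzaldehyde
Product: 18 (2S,3S)-2-(4-benzyloxy-3-methoxyphenyl)-7-methoxy-3-[(TIPS-oxy)methyl]-2,3-dihydro-1-benzofuran-5-carbaldehyde, via sodium alkoxide 16 (not isolated), via Meisenheimer adduct 17 (not isolated)
Conditions: NaH (1.2 equiv), THF/DMF (10:1), 0.02 M, 0 °C → rt; aqueous NH4Cl quench
Reagents that add atoms: none
Why: Sodium hydride turns the C2 hydroxyl into alkoxide 16, which adds to C7a, the fluorine-bearing carbon of ring B, to give adduct 17 with its negative charge spread onto the para formyl oxygen, and loss of fluoride then restores the aromatic ring. The closest known reaction type is the intramolecular SNAr O-arylation of secondary alkoxides on fluoroarenes activated by a para carbonyl group. Ring C is closed in the 5-exo-trig mode by forming the O1–C7a bond at an sp2 carbon. No stereocentre is created: C2 and C3 come from step 6, and since neither the C2–O bond nor any bond at C3 is broken, the anti open-chain pair is transcribed into the cis ring. The step needs chemoselective, irreversible closure through the secondary oxygen without epimerisation; this is secured by the TIPS ether, which resists base-induced silyl transfer and so keeps the primary oxygen out of play, by the lack of any carbonyl or other acidifying group next to C3, and by the loss of fluoride, which makes the less stable cis isomer kinetically final.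

Step 11
Reactants: 19 syringaldehyde
Product: 20 4-benzyloxy-3,5-dimethoxybenzaldehyde
Conditions: BnBr, K2CO3, DMF, 60 °C
Reagents that add atoms: benzyl bromide, BrCc1ccccc1
Why: Williamson etherification protects the phenol as a benzyl ether that is removed together with the ring A benzyl ether in the last step.

Step 12
Reactants: 20 4-benzyloxy-3,5-dimethoxybenzaldehyde
Product: 21 2-(4-benzyloxy-3,5-dimethoxyphenyl)-1,3-dithiane
Conditions: propane-1,3-dithiol, BF3·OEt2 (0.2 equiv), CH2Cl2, 0 °C → rt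
Reagents that add atoms: propane-1,3-dithiol, SCCCS
Why: Lewis acid-catalysed dithioacetalisation turns the aldehyde carbon into an acyl anion equivalent (umpolung).

Step 13
Reactants: 21 2-(4-benzyloxy-3,5-dimethoxyphenyl)-1,3-dithiane; 22 (5R)-5-(l-menthyloxy)furan-2(5H)-one; 18 (2S,3S)-2-(4-benzyloxy-3-methoxyphenyl)-7-methoxy-3-[(TIPS-oxy)methyl]-2,3-dihydro-1-benzofuran-5-carbaldehyde
Product: 25 (3S,4R,5R)-3-[(R)-DBF(hydroxy)methyl]-4-[2-Syr(Bn)-1,3-dithian-2-yl]-5-(MenO)dihydrofuran-2(3H)-one (major carbinol epimer shown), via lithiated dithiane 23 (not isolated), via lithium lactone enolate 24 (not isolated)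
Conditions: n-butyllithium, THF, −78 → −20 °C; 22, −78 °C; 18, −78 °C; AcOH quench at −78 °C
Reagents that add atoms: none
Why: Tandem conjugate addition–aldol reaction in which the dithiane anion adds 1,4 to the butenolide anti to the menthyloxy group (setting C8''), and the resulting enolate is trapped by aldehyde 18 anti to the new substituent (setting C8'), while the carbinol centre formed at C7' is erased in step 14 and both of its epimers are carried on.

Step 14
Reactants: 25 (3S,4R,5R)-3-[(R)-DBF(hydroxy)methyl]-4-[2-Syr(Bn)-1,3-dithian-2-yl]-5-(MenO)dihydrofuran-2(3H)-one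
Product: 26 (3S,4R,5R)-3-(DBF-carbonyl)-4-[Syr(Bn)-carbonyl]-5-(MenO)dihydrofuran-2(3H)-one
Conditions: Dess–Martin periodinane (5 equiv), MeCN/CH2Cl2/H2O (8:1:1), rt
Reagents that add atoms: water, O
Why: The periodinane carries out two known oxidations in one flask, the Dess–Martin oxidation of the secondary benzylic alcohol and the oxidative hydrolysis of the dithioketal, under near-neutral conditions that spare the benzylic ethers, so that both benzylic carbons reach the ketone level.

Step 15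
Reactants: 26 (3S,4R,5R)-3-(DBF-carbonyl)-4-[Syr(Bn)-carbonyl]-5-(MenO)dihydrofuran-2(3H)-one
Product: 28 (1S,2R,3R,4S)-1-DBF-4-Syr(Bn)-2,3-bis(hydroxymethyl)butane-1,4-diol, via dihydroxy lactone 27 (not isolated)
Conditions: Zn(BH4)2, Et2O/CH2Cl2, −40 → 0 °C; then LiAlH4, THF, 0 °C → rt; aqueous potassium sodium tartrate (KNaC4H4O6) work-up
Reagents that add atoms: none
Why: Chelation-controlled ketone reduction in which zinc bridges each aryl ketone oxygen and the oxygen on the adjacent C9 carbon (the lactone carbonyl for C7', an acetal oxygen for C7''), hydride attacks each chelate on the face away from the other ring substituent to set the syn (7'S,7''S) carbinols, and LiAlH4 then reduces the lactone and its acylal carbon to the two primary alcohols with loss of menthol, any acyl or acetal transfer among the alkoxides being harmless because every such isomer gives the same tetraol.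

Step 16
Reactants: 28 (1S,2R,3R,4S)-1-DBF-4-Syr(Bn)-2,3-bis(hydroxymethyl)butane-1,4-diol
Product: 30 (2S,3S)-2-(4-benzyloxy-3-methoxyphenyl)-5-[(1S,3aR,4S,6aR)-4-Syr(Bn)-tetrahydro-1H,3H-furo[3,4-c]furan-1-yl]-7-methoxy-3-[(TIPS-oxy)methyl]-2,3-dihydro-1-benzofuran, via bis(mesylate) 29 (not isolated)
Conditions: MsCl (2.1 equiv), pyridine, −20 °C; then 40 °C
Reagents that add atoms: none
Why: Sulfonylation is selective for the two primary hydroxyls, and each benzylic hydroxyl then displaces the mesylate of the opposite half in a 5-exo-tet SN2 closure at a primary carbon (Williamson-type cycloetherification), so no benzylic C–O bond is broken, the syn carbinols become the two exo aryl-bearing carbons, and no cation or acid threatens C2 of ring C.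

Step 17
Reactants: 30 (2S,3S)-2-(4-benzyloxy-3-methoxyphenyl)-5-[(1S,3aR,4S,6aR)-4-Syr(Bn)-tetrahydro-1H,3H-furo[3,4-c]furan-1-yl]-7-methoxy-3-[(TIPS-oxy)methyl]-2,3-dihydro-1-benzofuran
Product: 31 [(2S,3S)-2-(4-benzyloxy-3-methoxyphenyl)-5-[(1S,3aR,4S,6aR)-4-Syr(Bn)-tetrahydro-1H,3H-furo[3,4-c]furan-1-yl]-7-methoxy-2,3-dihydro-1-benzofuran-3-yl]methanol
Conditions: Bu4NF, AcOH (1:1), THF, 0 °C → rt
Reagents that add atoms: none
Why: Fluoride cleaves the silyl ether while both phenols are still benzylated, so no phenoxide can form and open ring C through a quinone methide.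

Step 18
Reactants: 31 [(2S,3S)-2-(4-benzyloxy-3-methoxyphenyl)-5-[(1S,3aR,4S,6aR)-4-Syr(Bn)-tetrahydro-1H,3H-furo[3,4-c]furan-1-yl]-7-methoxy-2,3-dihydro-1-benzofuran-3-yl]methanol
Product: 32 4-{(1S,3aR,4S,6aR)-4-[(2S,3S)-2-(4-hydroxy-3-methoxyphenyl)-3-(hydroxymethyl)-7-methoxy-2,3-dihydro-1-benzofuran-5-yl]tetrahydro-1H,3H-furo[3,4-c]furan-1-yl}-2,6-dimethoxyphenol (CNP0126146.1)
Conditions: H2 (1 atm), Pd/C (10 wt% palladium on carbon), EtOAc, rt, reaction stopped at full conversion
Reagents that add atoms: none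
Why: Hydrogenolysis of the two aryl benzyl ethers under neutral conditions is much faster than cleavage of the cyclic benzylic ethers of ring C and of the furofuran, and it frees the phenols without acid or base that could epimerise C2.

**Compound list**

1 | 4-fluoro-3-methoxybenzaldehyde | COc1cc(C=O)ccc1F | starting material
2 | 2-(4-fluoro-3-methoxyphenyl)-1,3-dioxolane | COc1cc(C2OCCO2)ccc1F | intermediate
3 | 2-[5-(1,3-dioxolan-2-yl)-2-fluoro-3-methoxyphenyl]-4,4,5,5-tetramethyl-1,3,2-dioxaborolane | COc1cc(C2OCCO2)cc(B3OC(C)(C)C(C)(C)O3)c1F | intermediate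
4 | ethyl bromoacetate | CCOC(=O)CBr | starting material
5 | ethyl [5-(1,3-dioxolan-2-yl)-2-fluoro-3-methoxyphenyl]acetate | CCOC(=O)Cc1cc(C2OCCO2)cc(OC)c1F | intermediate
6 | [5-(1,3-dioxolan-2-yl)-2-fluoro-3-methoxyphenyl]acetic acid | OC(=O)Cc1cc(C2OCCO2)cc(OC)c1F | intermediate
7 | (S)-4-benzyl-1,3-oxazolidin-2-one | O=C1N[C@@H](Cc2ccccc2)CO1 | starting material
8 | mixed anhydride of acid 6 with pivalic acid | COc1cc(C2OCCO2)cc(CC(=O)OC(=O)C(C)(C)C)c1F | intermediate (not isolated)
9 | (S)-4-benzyl-3-{[5-(1,3-dioxolan-2-yl)-2-fluoro-3-methoxyphenyl]acetyl}-1,3-oxazolidin-2-one | COc1cc(C2OCCO2)cc(CC(=O)N3C(=O)OC[C@@H]3Cc3ccccc3)c1F | intermediate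
10 | O-benzylvanillin (4-benzyloxy-3-methoxybenzaldehyde) | COc1cc(C=O)ccc1OCc1ccccc1 | starting material
11 | O-trimethylsilyl ether of aldol adduct 12 | COc1cc([C@@H](O[Si](C)(C)C)[C@H](C(=O)N2C(=O)OC[C@@H]2Cc2ccccc2)c2cc(C3OCCO3)cc(OC)c2F)ccc1OCc1ccccc1 | intermediate (not isolated)
12 | (4S)-4-benzyl-3-[(2R,3S)-3-(4-benzyloxy-3-methoxyphenyl)-2-[5-(1,3-dioxolan-2-yl)-2-fluoro-3-methoxyphenyl]-3-hydroxypropanoyl]-1,3-oxazolidin-2-one (anti) | COc1cc([C@@H](O)[C@H](C(=O)N2C(=O)OC[C@@H]2Cc2ccccc2)c2cc(C3OCCO3)cc(OC)c2F)ccc1OCc1ccccc1 | intermediate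
13 | (1S,2S)-1-(4-benzyloxy-3-methoxyphenyl)-2-[5-(1,3-dioxolan-2-yl)-2-fluoro-3-methoxyphenyl]propane-1,3-diol | COc1cc([C@@H](O)[C@H](CO)c2cc(C3OCCO3)cc(OC)c2F)ccc1OCc1ccccc1 | intermediate
14 | (1S,2S)-1-(4-benzyloxy-3-methoxyphenyl)-2-[5-(1,3-dioxolan-2-yl)-2-fluoro-3-methoxyphenyl]-3-(TIPS-oxy)propan-1-ol | COc1cc([C@@H](O)[C@H](CO[Si](C(C)C)(C(C)C)C(C)C)c2cc(C3OCCO3)cc(OC)c2F)ccc1OCc1ccccc1 | intermediate
15 | 3-[(1S,2S)-1-(4-benzyloxy-3-methoxyphenyl)-1-hydroxy-3-(TIPS-oxy)propan-2-yl]-4-fluoro-5-methoxybenzaldehyde (anti; key-step precursor) | COc1cc([C@@H](O)[C@H](CO[Si](C(C)C)(C(C)C)C(C)C)c2cc(C=O)cc(OC)c2F)ccc1OCc1ccccc1 | intermediate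
16 | sodium alkoxide of 15 | [Na+].COc1cc([C@@H]([O-])[C@H](CO[Si](C(C)C)(C(C)C)C(C)C)c2cc(C=O)cc(OC)c2F)ccc1OCc1ccccc1 | intermediate (not isolated)
17 | Meisenheimer adduct, sodium salt: C7a is sp3 and bears F and O1, with the charge on the formyl oxygen (configuration at C7a and enolate geometry not specified) | [Na+].COc1cc([C@H]2OC3(F)C(OC)=CC(=C[O-])C=C3[C@H]2CO[Si](C(C)C)(C(C)C)C(C)C)ccc1OCc1ccccc1 | intermediate (not isolated)
18 | (2S,3S)-2-(4-benzyloxy-3-methoxyphenyl)-7-methoxy-3-[(TIPS-oxy)methyl]-2,3-dihydro-1-benzofuran-5-carbaldehyde (cis; key-step product) | COc1cc([C@H]2Oc3c(OC)cc(C=O)cc3[C@H]2CO[Si](C(C)C)(C(C)C)C(C)C)ccc1OCc1ccccc1 | intermediate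
19 | syringaldehyde | COc1cc(C=O)cc(OC)c1O | starting material
20 | 4-benzyloxy-3,5-dimethoxybenzaldehyde | COc1cc(C=O)cc(OC)c1OCc1ccccc1 | intermediate
21 | 2-(4-benzyloxy-3,5-dimethoxyphenyl)-1,3-dithiane | COc1cc(C2SCCCS2)cc(OC)c1OCc1ccccc1 | intermediate
22 | (5R)-5-(l-menthyloxy)furan-2(5H)-one | O=C1O[C@@H](O[C@@H]2C[C@H](C)CC[C@H]2C(C)C)C=C1 | starting material
23 | 2-lithio-2-(4-benzyloxy-3,5-dimethoxyphenyl)-1,3-dithiane | COc1cc(C2([Li])SCCCS2)cc(OC)c1OCc1ccccc1 | intermediate (not isolated)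
24 | lithium enolate of (4R,5R)-4-[2-Syr(Bn)-1,3-dithian-2-yl]-5-(MenO)dihydrofuran-2(3H)-one | [Li]OC1=C[C@@H](C2(SCCCS2)c2cc(OC)c(OCc3ccccc3)c(OC)c2)[C@H](O[C@@H]2C[C@H](C)CC[C@H]2C(C)C)O1 | intermediate (not isolated)
25 | (3S,4R,5R)-3-[(R)-DBF(hydroxy)methyl]-4-[2-Syr(Bn)-1,3-dithian-2-yl]-5-(MenO)dihydrofuran-2(3H)-one (major carbinol epimer shown; the epimer is carried along) | O=C1O[C@@H](O[C@@H]2C[C@H](C)CC[C@H]2C(C)C)[C@H](C2(SCCCS2)c2cc(OC)c(OCc3ccccc3)c(OC)c2)[C@H]1[C@@H](O)c1cc(OC)c2O[C@H](c3ccc(OCc4ccccc4)c(OC)c3)[C@H](CO[Si](C(C)C)(C(C)C)C(C)C)c2c1 | intermediate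
26 | (3S,4R,5R)-3-(DBF-carbonyl)-4-[Syr(Bn)-carbonyl]-5-(MenO)dihydrofuran-2(3H)-one | O=C1O[C@@H](O[C@@H]2C[C@H](C)CC[C@H]2C(C)C)[C@H](C(=O)c2cc(OC)c(OCc3ccccc3)c(OC)c2)[C@H]1C(=O)c1cc(OC)c2O[C@H](c3ccc(OCc4ccccc4)c(OC)c3)[C@H](CO[Si](C(C)C)(C(C)C)C(C)C)c2c1 | intermediate
27 | (3S,4S,5R)-3-[(S)-DBF(hydroxy)methyl]-4-[(S)-Syr(Bn)(hydroxy)methyl]-5-(MenO)dihydrofuran-2(3H)-one | O=C1O[C@@H](O[C@@H]2C[C@H](C)CC[C@H]2C(C)C)[C@H]([C@H](O)c2cc(OC)c(OCc3ccccc3)c(OC)c2)[C@H]1[C@H](O)c1cc(OC)c2O[C@H](c3ccc(OCc4ccccc4)c(OC)c3)[C@H](CO[Si](C(C)C)(C(C)C)C(C)C)c2c1 | intermediate (not isolated)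
28 | (1S,2R,3R,4S)-1-DBF-4-Syr(Bn)-2,3-bis(hydroxymethyl)butane-1,4-diol | OC[C@H]([C@H](O)c1cc(OC)c2O[C@H](c3ccc(OCc4ccccc4)c(OC)c3)[C@H](CO[Si](C(C)C)(C(C)C)C(C)C)c2c1)[C@H](CO)[C@H](O)c1cc(OC)c(OCc2ccccc2)c(OC)c1 | intermediate
29 | bis(methanesulfonate) of the two primary hydroxyls of 28 | CS(=O)(=O)OC[C@H]([C@H](O)c1cc(OC)c2O[C@H](c3ccc(OCc4ccccc4)c(OC)c3)[C@H](CO[Si](C(C)C)(C(C)C)C(C)C)c2c1)[C@H](COS(C)(=O)=O)[C@H](O)c1cc(OC)c(OCc2ccccc2)c(OC)c1 | intermediate (not isolated)
30 | (2S,3S)-2-(4-benzyloxy-3-methoxyphenyl)-5-[(1S,3aR,4S,6aR)-4-Syr(Bn)-tetrahydro-1H,3H-furo[3,4-c]furan-1-yl]-7-methoxy-3-[(TIPS-oxy)methyl]-2,3-dihydro-1-benzofuran | COc1cc([C@H]2Oc3c(OC)cc([C@H]4OC[C@H]5[C@@H]4CO[C@@H]5c4cc(OC)c(OCc6ccccc6)c(OC)c4)cc3[C@H]2CO[Si](C(C)C)(C(C)C)C(C)C)ccc1OCc1ccccc1 | intermediate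
31 | [(2S,3S)-2-(4-benzyloxy-3-methoxyphenyl)-5-[(1S,3aR,4S,6aR)-4-Syr(Bn)-tetrahydro-1H,3H-furo[3,4-c]furan-1-yl]-7-methoxy-2,3-dihydro-1-benzofuran-3-yl]methanol | COc1cc([C@H]2Oc3c(OC)cc([C@H]4OC[C@H]5[C@@H]4CO[C@@H]5c4cc(OC)c(OCc6ccccc6)c(OC)c4)cc3[C@H]2CO)ccc1OCc1ccccc1 | intermediate
32 | 4-{(1S,3aR,4S,6aR)-4-[(2S,3S)-2-(4-hydroxy-3-methoxyphenyl)-3-(hydroxymethyl)-7-methoxy-2,3-dihydro-1-benzofuran-5-yl]tetrahydro-1H,3H-furo[3,4-c]furan-1-yl}-2,6-dimethoxyphenol (CNP0126146.1) | COc1cc([C@H]2Oc3c(OC)cc([C@H]4OC[C@H]5[C@@H]4CO[C@@H]5c4cc(OC)c(O)c(OC)c4)cc3[C@H]2CO)ccc1O | target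

**Step count**

- Total: 18 steps.
- Longest linear sequence: 16 steps (steps 1 to 10 and 13 to 18); steps 11 and 12 form a two-step side branch.

**Steps most likely to fail and their fallbacks**

Step 15 is the most exposed. The acetal oxygens on C9'' are weak donors, so the zinc chelate that steers hydride to the C7'' ketone may not form, and facial selectivity at that carbon may be poor; the wrong carbinol would end as an endo aryl group after step 16. The fallback sets the two carbinols one at a time and by different control elements. It sets out from 25. A Parikh–Doering oxidation (SO3·pyridine, DMSO, i-Pr2NEt, CH2Cl2, 0 °C) of the carbinol alone gives the keto dithiane F1. Zn(BH4)2 reduces this single β-keto lactone through the chelate with the lactone carbonyl to the syn alcohol F2. Hg(ClO4)2 and CaCO3 in aqueous THF then unmask the hydroxy ketone F3. LiBH(s-Bu)3 in THF at −78 °C reduces the aryl ketone under Felkin–Anh control, the bulky hydride arriving anti to the ring carbon C8' with the carbonyl oxygen beside C9'', which leads to the same (7''S) carbinol. This gives 27, which is treated with LiAlH4 as in step 15, and the route is rejoined at 28.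

Step 10 may suffer from side reactions of the free formyl group under alkoxide conditions: hydride transfer from the benzylic alkoxide to the aldehyde, or hemiacetal formation that ties up the nucleophile. The fallback keeps the disconnection but changes the activating group to one that is inert to alkoxide. It sets out from 15. Iodine and aqueous ammonia in THF convert the formyl group into the nitrile F4. NaH in THF closes ring C with the cyano group as the para activator and gives the cyclised nitrile F5. i-Bu2AlH in toluene at −78 °C, followed by hydrolysis of the aldimine, returns the aldehyde, and the route is rejoined at 18.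

Step 14 asks one reagent for two oxidations. The risks are over-oxidation at the doubly activated C8'–H of the β-keto lactone once it has formed, and incomplete unmasking of the hindered dithioketal. The fallback separates the two events and uses a thiophilic metal salt for the first. It sets out from 25. Hg(ClO4)2 and CaCO3 in aqueous THF unmask the ketone to give the hydroxy ketone F6. A Parikh–Doering oxidation (SO3·pyridine, DMSO, i-Pr2NEt) then gives the diketone, and the route is rejoined at 26.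

Further compounds
F1 | step 15 | (3S,4R,5R)-3-(DBF-carbonyl)-4-[2-Syr(Bn)-1,3-dithian-2-yl]-5-(MenO)dihydrofuran-2(3H)-one | O=C1O[C@@H](O[C@@H]2C[C@H](C)CC[C@H]2C(C)C)[C@H](C2(SCCCS2)c2cc(OC)c(OCc3ccccc3)c(OC)c2)[C@H]1C(=O)c1cc(OC)c2O[C@H](c3ccc(OCc4ccccc4)c(OC)c3)[C@H](CO[Si](C(C)C)(C(C)C)C(C)C)c2c1
F2 | step 15 | (3S,4R,5R)-3-[(S)-DBF(hydroxy)methyl]-4-[2-Syr(Bn)-1,3-dithian-2-yl]-5-(MenO)dihydrofuran-2(3H)-one | O=C1O[C@@H](O[C@@H]2C[C@H](C)CC[C@H]2C(C)C)[C@H](C2(SCCCS2)c2cc(OC)c(OCc3ccccc3)c(OC)c2)[C@H]1[C@H](O)c1cc(OC)c2O[C@H](c3ccc(OCc4ccccc4)c(OC)c3)[C@H](CO[Si](C(C)C)(C(C)C)C(C)C)c2c1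
F3 | step 15 | (3S,4R,5R)-3-[(S)-DBF(hydroxy)methyl]-4-[Syr(Bn)-carbonyl]-5-(MenO)dihydrofuran-2(3H)-one | O=C1O[C@@H](O[C@@H]2C[C@H](C)CC[C@H]2C(C)C)[C@H](C(=O)c2cc(OC)c(OCc3ccccc3)c(OC)c2)[C@H]1[C@H](O)c1cc(OC)c2O[C@H](c3ccc(OCc4ccccc4)c(OC)c3)[C@H](CO[Si](C(C)C)(C(C)C)C(C)C)c2c1
F4 | step 10 | 3-[(1S,2S)-1-(4-benzyloxy-3-methoxyphenyl)-1-hydroxy-3-(TIPS-oxy)propan-2-yl]-4-fluoro-5-methoxybenzonitrile | COc1cc([C@@H](O)[C@H](CO[Si](C(C)C)(C(C)C)C(C)C)c2cc(C#N)cc(OC)c2F)ccc1OCc1ccccc1
F5 | step 10 | (2S,3S)-2-(4-benzyloxy-3-methoxyphenyl)-7-methoxy-3-[(TIPS-oxy)methyl]-2,3-dihydro-1-benzofuran-5-carbonitrile | COc1cc([C@H]2Oc3c(OC)cc(C#N)cc3[C@H]2CO[Si](C(C)C)(C(C)C)C(C)C)ccc1OCc1ccccc1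
F6 | step 14 | (3S,4R,5R)-3-[(R)-DBF(hydroxy)methyl]-4-[Syr(Bn)-carbonyl]-5-(MenO)dihydrofuran-2(3H)-one | O=C1O[C@@H](O[C@@H]2C[C@H](C)CC[C@H]2C(C)C)[C@H](C(=O)c2cc(OC)c(OCc3ccccc3)c(OC)c2)[C@H]1[C@@H](O)c1cc(OC)c2O[C@H](c3ccc(OCc4ccccc4)c(OC)c3)[C@H](CO[Si](C(C)C)(C(C)C)C(C)C)c2c1
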